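## Retrosynthetic overview

1. Target (carotenoid numbering; ring A = C1–C6 with the C3 myristate, ring E = C1'–C6' with the C3' palmitate) ⇒ final C3'–O palmitoylation after desilylation of a C40 silyl ether that already carries the C3 myristate.
2. Key disconnection C6–C7: that C40 compound ⇒ the tosylhydrazone of O-myristoyl actinol (saturated ring A) + an all-E C31 polyenyl iodide bearing ring E; a Barluenga coupling forms the C6–C7 bond and the tetrasubstituted C5=C6 ring olefin in one operation.
3. Enabling feature: C6 of ring A lies between quaternary C1 (two methyl groups, no hydrogen) and C5 (one hydrogen, one methyl), and C7 and C8 are sp2, so the palladium alkyl at C6 has a single β-hydrogen and can only eliminate toward C5.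
4. C31 iodide ⇒ HWE at C11'=C12' between a ring-E C15 dienal (from (R)-α-ionone: two-carbon homologation, C3' allylic oxidation, CBS reduction) and a C16 iodohexaenyl phosphonate (C10 bisphosphonate + (2E,4E)-5-iodo-3-methylpenta-2,4-dienal, HWE at C11=C12).
5. Rings: none is constructed; ring A is bought as (4R,6R)-actinol and ring E as (R)-α-ionone, and only the ring-A double bond is made (in the key step).

Key step: step 15

Remark: enantioenriched (R)-α-ionone is taken as a purchasable starting material, and all polyene intermediates are assumed to be handled under argon with exclusion of light.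

## Route

Step 1
Reactants: 1 (4R,6R)-4-hydroxy-2,2,6-trimethylcyclohexan-1-one (actinol)
Product: 2 (1R,5R)-3,3,5-trimethyl-4-oxocyclohexyl tetradecanoate
Conditions: myristoyl chloride (1.2 equiv), pyridine, 4-(dimethylamino)pyridine (5 mol %), CH2Cl2, 0 °C to rt
Reagents that add atoms: tetradecanoyl chloride (myristoyl chloride), CCCCCCCCCCCCCC(=O)Cl
Why: Nucleophilic acyl substitution (amine-catalysed O-acylation) of the unhindered secondary alcohol, whose configuration (the later C3 of ring A) is taken unchanged from the chiral pool because the C–O bond is not broken.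

Step 2
Reactants: 2 (1R,5R)-3,3,5-trimethyl-4-oxocyclohexyl tetradecanoate
Product: 3 (1R,5R)-3,3,5-trimethyl-4-[2-(4-methylbenzenesulfonyl)hydrazinylidene]cyclohexyl tetradecanoate
Conditions: TsNHNH2 (1.3 equiv), pyridinium p-toluenesulfonate (10 mol %), THF, 4 Å molecular sieves, 55 °C
Reagents that add atoms: 4-methylbenzenesulfonohydrazide, Cc1ccc(cc1)S(=O)(=O)NN
Why: Acid-catalysed condensation (hydrazone formation) at the hindered ketone is driven by removal of water, leaves the ester and the carbinol centre untouched, and the methyl-bearing centre next to the C=N is destroyed later anyway.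

Step 3
Reactants: 4 (2E,4E,6E)-2,7-dimethylocta-2,4,6-trienedial
Product: 5 (2E,4E,6E)-2,7-dimethylocta-2,4,6-triene-1,8-diol
Conditions: NaBH4 (1.1 equiv), MeOH/THF, 0 °C
Reagents that add atoms: none
Why: 1,2-Hydride reduction of both conjugated aldehydes gives the diol with the triene geometry retained and no stereocentre formed.

Step 4
Reactants: 5 (2E,4E,6E)-2,7-dimethylocta-2,4,6-triene-1,8-diol
Product: 6 (2E,4E,6E)-1,8-dibromo-2,7-dimethylocta-2,4,6-triene
Conditions: PBr3 (0.75 equiv), pyridine (cat.), Et2O, −10 °C, dark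
Reagents that add atoms: phosphorus tribromide, BrP(Br)Br
Why: Bromide displaces the phosphite-activated primary allylic hydroxyl groups (SN2 at primary carbon), and the conjugated primary bromide is the favoured allylic isomer.

Step 5
Reactants: 6 (2E,4E,6E)-1,8-dibromo-2,7-dimethylocta-2,4,6-triene
Product: 7 tetraethyl [(2E,4E,6E)-2,7-dimethylocta-2,4,6-triene-1,8-diyl]bis(phosphonate)
Conditions: P(OEt)3 (neat, excess), 120 °C
Reagents that add atoms: triethyl phosphite, CCOP(OCC)OCC
Why: Double Michaelis–Arbuzov reaction of the primary allylic bromides, with loss of bromoethane, gives the bisphosphonate without change of olefin geometry.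

Step 6
Reactants: 8 (2E)-3-methylpent-2-en-4-yn-1-ol
Product: 10 (2E,4E)-5-iodo-3-methylpenta-2,4-dien-1-ol, via dienylstannane 9 (not isolated)
Conditions: Bu3SnH (1.1 equiv), PdCl2(PPh3)2 (2 mol %), THF, 0 °C; then I2 (1.1 equiv), CH2Cl2, 0 °C, dark
Reagents that add atoms: tributyltin hydride, CCCC[SnH](CCCC)CCCC (tin stays only in 9); iodine, II
Why: Palladium-catalysed syn-hydrostannation of the terminal alkyne should place tin on the terminal carbon with E geometry, and iododestannylation proceeds with retention, so the (4E)-alkenyl iodide results while the (2E) olefin is bought in.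

Step 7
Reactants: 10 (2E,4E)-5-iodo-3-methylpenta-2,4-dien-1-ol
Product: 11 (2E,4E)-5-iodo-3-methylpenta-2,4-dienal
Conditions: MnO2 (15 equiv), CH2Cl2, rt, dark
Reagents that add atoms: none
Why: Activated MnO2 oxidises the allylic alcohol selectively to the enal without touching the alkenyl iodide or the olefin geometry.

Step 8
Reactants: 7 tetraethyl [(2E,4E,6E)-2,7-dimethylocta-2,4,6-triene-1,8-diyl]bis(phosphonate); 11 (2E,4E)-5-iodo-3-methylpenta-2,4-dienal
Product: 12 diethyl [(2E,4E,6E,8E,10E,12E)-13-iodo-2,7,11-trimethyltrideca-2,4,6,8,10,12-hexaen-1-yl]phosphonate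
Conditions: 7 (3 equiv), NaN(SiMe3)2 (1.0 equiv), THF, −78 °C; then 11, −78 to 0 °C, dark
Reagents that add atoms: none
Why: Horner–Wadsworth–Emmons olefination of the mono-anion of the bisphosphonate (kept in excess so that one end reacts) with the enal forms the C11=C12 bond, should be E-selective as usual for stabilised allylic phosphonate anions, and spares the (E)-alkenyl iodide, which cannot undergo anti elimination.

Step 9
Reactants: 13 (R)-α-ionone, (3E)-4-[(1R)-2,6,6-trimethylcyclohex-2-en-1-yl]but-3-en-2-one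
Product: 14 (2E,4E)-3-methyl-5-[(1R)-2,6,6-trimethylcyclohex-2-en-1-yl]penta-2,4-dienenitrile
Conditions: (EtO)2P(O)CH2CN (1.5 equiv), NaH (1.4 equiv), THF, 0 °C to rt
Reagents that add atoms: diethyl cyanomethylphosphonate, CCOP(=O)(CC#N)OCC
Why: Horner–Wadsworth–Emmons olefination of the methyl ketone adds C10' and C11' and should favour the E trisubstituted olefin (minor Z isomer separable), while the weakly basic phosphonate anion does not touch the C6' stereocentre that is bought in with 13.

Step 10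
Reactants: 14 (2E,4E)-3-methyl-5-[(1R)-2,6,6-trimethylcyclohex-2-en-1-yl]penta-2,4-dienenitrile
Product: 15 (2E,4E)-3-methyl-5-[(1R)-2,6,6-trimethyl-4-oxocyclohex-2-en-1-yl]penta-2,4-dienenitrile
Conditions: Rh2(cap)4 (cap = caprolactamate, 1 mol %), t-BuOOH (70% aq., 5 equiv), CH2Cl2, rt
Reagents that add atoms: tert-butyl hydroperoxide, CC(C)(C)OO
Why: Radical allylic C–H oxidation by tert-butylperoxyl radicals (dirhodium carboxamidate catalysis) should convert the ring methylene C3' into the enone carbonyl, because C3' is the least hindered allylic site whereas C6'–H is shielded by the geminal methyl groups and the C5' methyl, and the neutral medium preserves the C6' centre.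

Step 11
Reactants: 15 (2E,4E)-3-methyl-5-[(1R)-2,6,6-trimethyl-4-oxocyclohex-2-en-1-yl]penta-2,4-dienenitrile
Product: 16 (2E,4E)-5-[(1R,4R)-4-hydroxy-2,6,6-trimethylcyclohex-2-en-1-yl]-3-methylpenta-2,4-dienenitrile
Conditions: (S)-1-methyl-3,3-diphenyltetrahydro-1H,3H-pyrrolo[1,2-c][1,3,2]oxazaborole ((S)-Me-CBS, 20 mol %), catecholborane (1.5 equiv), toluene, −78 °C
Reagents that add atoms: none
Why: Corey–Bakshi–Shibata reduction is 1,2-selective for the enone, and with the olefinic flank C4'=C5' acting as the larger group the (S)-catalyst should deliver hydride to the face that gives the (3'R) carbinol, trans to the C6' side chain, reagent control being expected to override the weak bias of the remote C6' centre.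

Step 12
Reactants: 16 (2E,4E)-5-[(1R,4R)-4-hydroxy-2,6,6-trimethylcyclohex-2-en-1-yl]-3-methylpenta-2,4-dienenitrile
Product: 17 (2E,4E)-5-[(1R,4R)-4-{[tert-butyl(dimethyl)silyl]oxy}-2,6,6-trimethylcyclohex-2-en-1-yl]-3-methylpenta-2,4-dienenitrile
Conditions: TBSCl (1.3 equiv), imidazole (2.5 equiv), DMF, rt
Reagents that add atoms: tert-butyldimethylsilyl chloride, CC(C)(C)[Si](C)(C)Cl
Why: Imidazole-mediated O-silylation of the secondary allylic alcohol proceeds with retention (the C–O bond is not broken) and masks the allylic oxygen against base and against ionisation by palladium later.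

Step 13
Reactants: 17 (2E,4E)-5-[(1R,4R)-4-{[tert-butyl(dimethyl)silyl]oxy}-2,6,6-trimethylcyclohex-2-en-1-yl]-3-methylpenta-2,4-dienenitrile
Product: 18 (2E,4E)-5-[(1R,4R)-4-{[tert-butyl(dimethyl)silyl]oxy}-2,6,6-trimethylcyclohex-2-en-1-yl]-3-methylpenta-2,4-dienal
Conditions: i-Bu2AlH (1.3 equiv), toluene, −78 °C; then aq. potassium sodium tartrate, 0 °C
Reagents that add atoms: water, O
Why: Partial reduction of the conjugated nitrile stops at the aluminium aldimine, which is hydrolysed on work-up to the dienal (nitrile-to-aldehyde reduction) without affecting the silyl ether, the olefin geometry or either stereocentre.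

Step 14
Reactants: 12 diethyl [(2E,4E,6E,8E,10E,12E)-13-iodo-2,7,11-trimethyltrideca-2,4,6,8,10,12-hexaen-1-yl]phosphonate; 18 (2E,4E)-5-[(1R,4R)-4-{[tert-butyl(dimethyl)silyl]oxy}-2,6,6-trimethylcyclohex-2-en-1-yl]-3-methylpenta-2,4-dienal
Product: 19 tert-butyl{[(1R,4R)-4-[(1E,3E,5E,7E,9E,11E,13E,15E,17E)-18-iodo-3,7,12,16-tetramethyloctadeca-1,3,5,7,9,11,13,15,17-nonaen-1-yl]-3,5,5-trimethylcyclohex-2-en-1-yl]oxy}dimethylsilane (all-E C31 polyenyl iodide)
Conditions: 12 (1.1 equiv), NaN(SiMe3)2 (1.05 equiv), THF, −78 °C; then 18, −78 to 0 °C, dark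
Reagents that add atoms: none
Why: Horner–Wadsworth–Emmons olefination forms the C11'=C12' bond with the E preference of stabilised phosphonate anions, and fast carbonyl addition at low temperature should outrun deprotonation at the doubly allylic C6' centre.

Step 15
Reactants: 3 (1R,5R)-3,3,5-trimethyl-4-[2-(4-methylbenzenesulfonyl)hydrazinylidene]cyclohexyl tetradecanoate; 19 all-E C31 polyenyl iodide
Product: 21 (3R,3'R,6'R)-3'-[(tert-butyldimethylsilyl)oxy]-β,ε-caroten-3-yl tetradecanoate, via diazoalkane 20 (not isolated)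
Conditions: 3 (1.5 equiv), Pd2(dba)3 (5 mol %), 2-dicyclohexylphosphino-2',4',6'-triisopropylbiphenyl (XPhos, 20 mol %), LiOtBu (3.3 equiv), 1,4-dioxane, 80 °C, argon, dark
Reagents that add atoms: none
Why: LiOtBu converts hydrazone 3 into diazoalkane 20 (Bamford–Stevens), zerovalent palladium inserts into the C7–I bond of 19 to give an alkenylpalladium iodide (divalent palladium) that captures 20 as a palladium carbene at ring-A C6, migratory insertion of the C7 alkenyl group forms the C6–C7 bond, and syn β-hydride elimination of C5–H installs the C5=C6 olefin before base returns the catalyst to zerovalent palladium. The closest known reaction type is the palladium-catalysed cross-coupling of N-tosylhydrazones with alkenyl halides to conjugated dienes (Barluenga coupling), applied here to a hindered cyclohexanone hydrazone and a polyenyl iodide. No ring is closed and no stereocentre is created: C3 of ring A and both centres of ring E are spectators, the methyl-bearing centre of 3 is deliberately destroyed, and the C7=C8 olefin should stay E because the allylpalladium intermediate keeps the polyene chain syn. The step needs regioselective elimination and chemoselectivity; the first is secured by the substrate, since C1 is quaternary and the chain-side β-carbons are sp2, leaving C5–H as the only β-hydrogen, and the second by masking the allylic oxygen of ring E as a silyl ether that zerovalent palladium cannot ionise, while the ester should tolerate the hindered lithium alkoxide. In one operation the step joins ring A to the C31 polyene at the most congested bond, creates the tetrasubstituted ring olefin and completes the conjugated decaene, starting from a derivative of a saturated chiral-pool ketone.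

Step 16
Reactants: 21 (3R,3'R,6'R)-3'-[(tert-butyldimethylsilyl)oxy]-β,ε-caroten-3-yl tetradecanoate
Product: 22 (3R,3'R,6'R)-3'-hydroxy-β,ε-caroten-3-yl tetradecanoate (lutein 3-O-myristate)
Conditions: Bu4NF (3 equiv), AcOH (3 equiv), THF, rt, dark
Reagents that add atoms: none
Why: Fluoride-induced cleavage of the Si–O bond (desilylation), buffered with acetic acid so that the myristate is not cleaved and the acid-sensitive allylic alcohol of ring E is not ionised, retains the C3' configuration because the C–O bond is not broken.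

Step 17
Reactants: 22 (3R,3'R,6'R)-3'-hydroxy-β,ε-caroten-3-yl tetradecanoate
Product: 23 (3R,3'R,6'R)-3-(tetradecanoyloxy)-β,ε-caroten-3'-yl hexadecanoate (target)
Conditions: palmitoyl chloride (1.5 equiv), pyridine, 4-(dimethylamino)pyridine (10 mol %), CH2Cl2, 0 °C to rt, dark
Reagents that add atoms: hexadecanoyl chloride (palmitoyl chloride), CCCCCCCCCCCCCCCC(=O)Cl
Why: Amine-catalysed O-acylation of the only free hydroxyl, with retention at C3' since the C–O bond is not broken, completes the unsymmetrical diester whose acyl pattern was fixed by the order of events.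

## Compound list

1 | (4R,6R)-4-hydroxy-2,2,6-trimethylcyclohexan-1-one (actinol) | O=C1[C@H](C)C[C@@H](O)CC1(C)C | starting material
2 | (1R,5R)-3,3,5-trimethyl-4-oxocyclohexyl tetradecanoate | O=C1[C@H](C)C[C@@H](OC(=O)CCCCCCCCCCCCC)CC1(C)C | intermediate
3 | (1R,5R)-3,3,5-trimethyl-4-[2-(4-methylbenzenesulfonyl)hydrazinylidene]cyclohexyl tetradecanoate (NH anti to the CMe2 carbon) | Cc1ccc(cc1)S(=O)(=O)N/N=C2\[C@H](C)C[C@@H](OC(=O)CCCCCCCCCCCCC)CC2(C)C | intermediate
4 | (2E,4E,6E)-2,7-dimethylocta-2,4,6-trienedial | O=C/C(C)=C/C=C/C=C(C)/C=O | starting material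
5 | (2E,4E,6E)-2,7-dimethylocta-2,4,6-triene-1,8-diol | OC/C(C)=C/C=C/C=C(C)/CO | intermediate
6 | (2E,4E,6E)-1,8-dibromo-2,7-dimethylocta-2,4,6-triene | BrC/C(C)=C/C=C/C=C(C)/CBr | intermediate
7 | tetraethyl [(2E,4E,6E)-2,7-dimethylocta-2,4,6-triene-1,8-diyl]bis(phosphonate) | CCOP(=O)(OCC)C/C(C)=C/C=C/C=C(C)/CP(=O)(OCC)OCC | intermediate
8 | (2E)-3-methylpent-2-en-4-yn-1-ol | C#C/C(C)=C/CO | starting material
9 | (2E,4E)-3-methyl-5-(tributylstannyl)penta-2,4-dien-1-ol | CCCC[Sn](CCCC)(CCCC)/C=C/C(C)=C/CO | intermediate (not isolated)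
10 | (2E,4E)-5-iodo-3-methylpenta-2,4-dien-1-ol | I/C=C/C(C)=C/CO | intermediate
11 | (2E,4E)-5-iodo-3-methylpenta-2,4-dienal | I/C=C/C(C)=C/C=O | intermediate
12 | diethyl [(2E,4E,6E,8E,10E,12E)-13-iodo-2,7,11-trimethyltrideca-2,4,6,8,10,12-hexaen-1-yl]phosphonate | CCOP(=O)(OCC)C/C(C)=C/C=C/C=C(C)/C=C/C=C(C)/C=C/I | intermediate
13 | (R)-α-ionone, (3E)-4-[(1R)-2,6,6-trimethylcyclohex-2-en-1-yl]but-3-en-2-one | CC(=O)/C=C/[C@H]1C(C)=CCCC1(C)C | starting material
14 | (2E,4E)-3-methyl-5-[(1R)-2,6,6-trimethylcyclohex-2-en-1-yl]penta-2,4-dienenitrile | N#C/C=C(C)/C=C/[C@H]1C(C)=CCCC1(C)C | intermediate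
15 | (2E,4E)-3-methyl-5-[(1R)-2,6,6-trimethyl-4-oxocyclohex-2-en-1-yl]penta-2,4-dienenitrile | N#C/C=C(C)/C=C/[C@H]1C(C)=CC(=O)CC1(C)C | intermediate
16 | (2E,4E)-5-[(1R,4R)-4-hydroxy-2,6,6-trimethylcyclohex-2-en-1-yl]-3-methylpenta-2,4-dienenitrile | O[C@H]1C=C(C)[C@H](/C=C/C(C)=C/C#N)C(C)(C)C1 | intermediate
17 | (2E,4E)-5-[(1R,4R)-4-{[tert-butyl(dimethyl)silyl]oxy}-2,6,6-trimethylcyclohex-2-en-1-yl]-3-methylpenta-2,4-dienenitrile | CC(C)(C)[Si](C)(C)O[C@H]1C=C(C)[C@H](/C=C/C(C)=C/C#N)C(C)(C)C1 | intermediate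
18 | (2E,4E)-5-[(1R,4R)-4-{[tert-butyl(dimethyl)silyl]oxy}-2,6,6-trimethylcyclohex-2-en-1-yl]-3-methylpenta-2,4-dienal | CC(C)(C)[Si](C)(C)O[C@H]1C=C(C)[C@H](/C=C/C(C)=C/C=O)C(C)(C)C1 | intermediate
19 | tert-butyl{[(1R,4R)-4-[(1E,3E,5E,7E,9E,11E,13E,15E,17E)-18-iodo-3,7,12,16-tetramethyloctadeca-1,3,5,7,9,11,13,15,17-nonaen-1-yl]-3,5,5-trimethylcyclohex-2-en-1-yl]oxy}dimethylsilane | CC(C)(C)[Si](C)(C)O[C@H]1C=C(C)[C@H](/C=C/C(C)=C/C=C/C(C)=C/C=C/C=C(C)/C=C/C=C(C)/C=C/I)C(C)(C)C1 | intermediate
20 | (1R,5R)-4-diazo-3,3,5-trimethylcyclohexyl tetradecanoate | [N-]=[N+]=C1[C@H](C)C[C@@H](OC(=O)CCCCCCCCCCCCC)CC1(C)C | intermediate (not isolated)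
21 | (3R,3'R,6'R)-3'-[(tert-butyldimethylsilyl)oxy]-β,ε-caroten-3-yl tetradecanoate | CC(C)(C)[Si](C)(C)O[C@H]1C=C(C)[C@H](/C=C/C(C)=C/C=C/C(C)=C/C=C/C=C(C)/C=C/C=C(C)/C=C/C2=C(C)C[C@@H](OC(=O)CCCCCCCCCCCCC)CC2(C)C)C(C)(C)C1 | intermediate
22 | (3R,3'R,6'R)-3'-hydroxy-β,ε-caroten-3-yl tetradecanoate | O[C@H]1C=C(C)[C@H](/C=C/C(C)=C/C=C/C(C)=C/C=C/C=C(C)/C=C/C=C(C)/C=C/C2=C(C)C[C@@H](OC(=O)CCCCCCCCCCCCC)CC2(C)C)C(C)(C)C1 | intermediate
23 | (3R,3'R,6'R)-3-(tetradecanoyloxy)-β,ε-caroten-3'-yl hexadecanoate | CCCCCCCCCCCCCCCC(=O)O[C@H]1C=C(C)[C@H](/C=C/C(C)=C/C=C/C(C)=C/C=C/C=C(C)/C=C/C=C(C)/C=C/C2=C(C)C[C@@H](OC(=O)CCCCCCCCCCCCC)CC2(C)C)C(C)(C)C1 | target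

## Step count and risks

Total step count: 17 steps.

Longest linear sequence: 9 steps (13 → 14 → 15 → 16 → 17 → 18 → 19 → 21 → 22 → 23; steps 9 to 17).

Three steps most likely to fail:

1. Step 15 (hydrazone–iodide coupling). Carbene formation and migratory insertion at the doubly flanked C6 may be slow. Then alkene formation by 1,2-hydride shift of the diazo compound, reduction of the iodide, E/Z scrambling of the polyene, or base-induced loss of the acyl group can take over. The fallback sets out from ketone 2 and iodide 19 and comes back to the route at 21. Ketone 2 is treated with Tf2O and 2,6-di-tert-butyl-4-methylpyridine in CH2Cl2 (only the methyl-bearing side can enolise) to give the enol triflate (1R)-3,5,5-trimethyl-4-{[(trifluoromethyl)sulfonyl]oxy}cyclohex-3-en-1-yl tetradecanoate F1. Miyaura borylation (bis(pinacolato)diboron, PdCl2(PPh3)2, PPh3, KOPh, toluene, 50 °C) converts it into (1R)-3,5,5-trimethyl-4-(4,4,5,5-tetramethyl-1,3,2-dioxaborolan-2-yl)cyclohex-3-en-1-yl tetradecanoate F2. Suzuki–Miyaura coupling of this boronate with 19 (Pd(OAc)2, 2-dicyclohexylphosphino-2',6'-dimethoxybiphenyl, K3PO4, THF/water, 40 °C) gives 21.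

2. Step 11 (catalyst-controlled ketone reduction). Facial selectivity may be insufficient if the bulky CH2–CMe2 flank competes with the olefinic flank for the role of the large group. The fallback sets out from enone 15 and comes back to the route at 18. Enone 15 is reduced with no demand on facial selectivity (Luche reduction: NaBH4, CeCl3·7H2O, MeOH, −40 °C) and the C3' epimers are separated; the trans epimer is 16 itself. The cis epimer (2E,4E)-5-[(1R,4S)-4-hydroxy-2,6,6-trimethylcyclohex-2-en-1-yl]-3-methylpenta-2,4-dienenitrile F3 is inverted by Mitsunobu esterification with benzoic acid (PPh3, diisopropyl azodicarboxylate, THF, 0 °C) to (1R,4R)-4-[(1E,3E)-4-cyano-3-methylbuta-1,3-dien-1-yl]-3,5,5-trimethylcyclohex-2-en-1-yl benzoate F4. Excess i-Bu2AlH then cleaves the benzoate and reduces the nitrile in one operation to (2E,4E)-5-[(1R,4R)-4-hydroxy-2,6,6-trimethylcyclohex-2-en-1-yl]-3-methylpenta-2,4-dienal F5, and silylation (TBSCl, imidazole, DMF) gives 18.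

3. Step 10 (allylic C–H oxidation). Hydrogen abstraction may occur at the doubly allylic C6'–H or at the ring methyl instead of C3', with over-oxidation and erosion of the C6' centre. The fallback sets out from nitrile 14 and comes back to the route at 15, using no C–H abstraction. The ring olefin is epoxidised (mCPBA, NaHCO3, CH2Cl2, 0 °C) to (2E,4E)-3-methyl-5-[(2R)-1,3,3-trimethyl-7-oxabicyclo[4.1.0]heptan-2-yl]penta-2,4-dienenitrile F6. Sodium phenylselenide (PhSeSePh, NaBH4, EtOH) opens it at the secondary epoxide carbon to (2E,4E)-5-[(1R)-2-hydroxy-2,6,6-trimethyl-3-(phenylselanyl)cyclohexyl]-3-methylpenta-2,4-dienenitrile F7. H2O2 oxidises this to the selenoxide (2E,4E)-5-[(1R)-2-hydroxy-2,6,6-trimethyl-3-(phenylseleninyl)cyclohexyl]-3-methylpenta-2,4-dienenitrile F8, which eliminates in the flask away from the carbinol carbon to the tertiary allylic alcohol (2E,4E)-5-[(1R)-2-hydroxy-2,6,6-trimethylcyclohex-3-en-1-yl]-3-methylpenta-2,4-dienenitrile F9. Oxidative 1,3-transposition (Babler–Dauben oxidation) with pyridinium chlorochromate (C5H5NH)[CrO3Cl] in CH2Cl2 then gives 15.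

## Further compounds

F1 | step 15 | (1R)-3,5,5-trimethyl-4-{[(trifluoromethyl)sulfonyl]oxy}cyclohex-3-en-1-yl tetradecanoate | FC(F)(F)S(=O)(=O)OC1=C(C)C[C@@H](OC(=O)CCCCCCCCCCCCC)CC1(C)C
F2 | step 15 | (1R)-3,5,5-trimethyl-4-(4,4,5,5-tetramethyl-1,3,2-dioxaborolan-2-yl)cyclohex-3-en-1-yl tetradecanoate | CC1(C)OB(OC1(C)C)C2=C(C)C[C@@H](OC(=O)CCCCCCCCCCCCC)CC2(C)C
F3 | step 11 | (2E,4E)-5-[(1R,4S)-4-hydroxy-2,6,6-trimethylcyclohex-2-en-1-yl]-3-methylpenta-2,4-dienenitrile | O[C@@H]1C=C(C)[C@H](/C=C/C(C)=C/C#N)C(C)(C)C1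
F4 | step 11 | (1R,4R)-4-[(1E,3E)-4-cyano-3-methylbuta-1,3-dien-1-yl]-3,5,5-trimethylcyclohex-2-en-1-yl benzoate | O=C(O[C@H]1C=C(C)[C@H](/C=C/C(C)=C/C#N)C(C)(C)C1)c2ccccc2
F5 | step 11 | (2E,4E)-5-[(1R,4R)-4-hydroxy-2,6,6-trimethylcyclohex-2-en-1-yl]-3-methylpenta-2,4-dienal | O[C@H]1C=C(C)[C@H](/C=C/C(C)=C/C=O)C(C)(C)C1
F6 | step 10 | (2E,4E)-3-methyl-5-[(2R)-1,3,3-trimethyl-7-oxabicyclo[4.1.0]heptan-2-yl]penta-2,4-dienenitrile (epoxide carbons as formed, either diastereomer) | N#C/C=C(C)/C=C/[C@H]1C2(C)OC2CCC1(C)C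
F7 | step 10 | (2E,4E)-5-[(1R)-2-hydroxy-2,6,6-trimethyl-3-(phenylselanyl)cyclohexyl]-3-methylpenta-2,4-dienenitrile | N#C/C=C(C)/C=C/[C@H]1C(C)(O)C([Se]c2ccccc2)CCC1(C)C
F8 | step 10 | (2E,4E)-5-[(1R)-2-hydroxy-2,6,6-trimethyl-3-(phenylseleninyl)cyclohexyl]-3-methylpenta-2,4-dienenitrile | N#C/C=C(C)/C=C/[C@H]1C(C)(O)C([Se](=O)c2ccccc2)CCC1(C)C
F9 | step 10 | (2E,4E)-5-[(1R)-2-hydroxy-2,6,6-trimethylcyclohex-3-en-1-yl]-3-methylpenta-2,4-dienenitrile | N#C/C=C(C)/C=C/[C@H]1C(C)(O)C=CCC1(C)C
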